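**Retrosynthetic overview**
- Target ⇐ global desilylation ⇐ O-acetylation ⇐ Morita–Baylis–Hillman hydroxymethylation of the epoxy-enone ⇐ C1 oxidation; the C1'–C2' bond comes from a CrCl2/NiCl2 (Nozaki–Hiyama–Kishi) coupling of fragment A (ring epoxy-aldehyde) with fragment B (C2'–C12' trienyl iodide), and C1' is then set by oxidation and chelation-controlled reduction.
- Fragment A: the only carbocycle is closed by ring-closing metathesis (C2=C3) of an acyclic epoxy-diene.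
- The epoxide is made before the ring, by hydroxyl-directed epoxidation of a (Z)-trisubstituted allylic alcohol built from but-2-yne-1,4-diol (C1, C6, C5, C1'), acrolein (C4, C3; asymmetric addition sets C4) and CH2=CHMgBr (C2).
- Fragment B: from pent-4-yn-1-ol by two Cp2ZrCl2/AlMe3 carboalumination–iodinations (E), a Still–Gennari olefination (Z) and a Suzuki coupling with an enyne boronate from bis(trimethylsilyl)butadiyne.
- Ring order: oxirane first, then the cyclohexene by metathesis.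

Convention: C1–C6 (ring; C1 = carbonyl carbon, C5/C6 = epoxide) and C1'–C12' (chain) are the target's locants. CIP letters in names are those of each compound and switch with protecting groups; no stereocentre is inverted once set.

**Fragment A (steps 1–10)**

Step 1
Reactants: 1 but-2-yne-1,4-diol
Product: 2 4-[(4-methoxybenzyl)oxy]but-2-yn-1-ol
Conditions: NaH (1 equiv), 4-methoxybenzyl chloride (1 equiv), Bu4NI (cat.), 1 (3 equiv), THF/DMF, 0 °C to rt
Reagents that add atoms: 4-methoxybenzyl chloride, COc1ccc(CCl)cc1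
Why: Williamson etherification in which a threefold excess of the cheap symmetric diol makes mono-alkylation dominant.

Step 2
Reactants: 2 4-[(4-methoxybenzyl)oxy]but-2-yn-1-ol
Product: 4 (Z)-3-iodo-4-[(4-methoxybenzyl)oxy]but-2-en-1-ol, via sodium alkenylaluminate 3 (not isolated)
Conditions: NaAlH2(OCH2CH2OMe)2, THF, 0 °C; then I2, THF, -78 °C
Reagents that add atoms: iodine, II
Why: Hydroxyl-directed trans-hydroalumination puts aluminium on the distal alkyne carbon in a five-membered alkoxyaluminate, and iodinolysis with retention gives the iodide cis to CH2OH (Z).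

Step 3
Reactants: 4 (Z)-3-iodo-4-[(4-methoxybenzyl)oxy]but-2-en-1-ol, 5 acrolein
Product: 6 (2Z,4S)-3-{[(4-methoxybenzyl)oxy]methyl}hexa-2,5-diene-1,4-diol
Conditions: CrCl2 (3 equiv), NiCl2 (2 mol%), N-[2-(4-isopropyl-4,5-dihydrooxazol-2-yl)-6-methylphenyl]methanesulfonamide (antipode that gives the 4S alcohol, 3.3 equiv), Et3N, THF, rt
Reagents that add atoms: none
Why: Asymmetric Nozaki–Hiyama–Kishi alkenylation, in which the alkenyl–CrCl2 species forms with retention of alkene geometry, tolerates the free OH, and the chiral sulfonamide on chromium selects the aldehyde face to set C4 as S (ee checked by Mosher ester).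

Step 4
Reactants: 6 (2Z,4S)-3-{[(4-methoxybenzyl)oxy]methyl}hexa-2,5-diene-1,4-diol
Product: 7 (1S)-1-[(2R,3S)-3-(hydroxymethyl)-2-{[(4-methoxybenzyl)oxy]methyl}oxiran-2-yl]prop-2-en-1-ol
Conditions: mCPBA (1.1 equiv), NaHCO3, CH2Cl2, 0 °C
Reagents that add atoms: 3-chloroperbenzoic acid, OOC(=O)c1cccc(Cl)c1
Why: Hydroxyl-directed (Henbest) epoxidation of the electron-rich trisubstituted alkene, in which A(1,3) strain with the cis CH2OH holds C4–H in the alkene plane so the peracid bound to C4–OH attacks the face syn to that OH, giving the threo epoxy alcohol (C5 and C6 set; epoxide trans to C4–O in the later ring).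

Step 5
Reactants: 7 (1S)-1-[(2R,3S)-3-(hydroxymethyl)-2-{[(4-methoxybenzyl)oxy]methyl}oxiran-2-yl]prop-2-en-1-ol
Product: 8 (2S,3S)-2-{[(4-methoxybenzyl)oxy]methyl}-3-[(triethylsilyloxy)methyl]-2-[(1S)-1-(triethylsilyloxy)prop-2-en-1-yl]oxirane
Conditions: Et3SiCl (2.5 equiv), imidazole, CH2Cl2, 0 °C
Reagents that add atoms: chlorotriethylsilane, CC[Si](Cl)(CC)CC
Why: Standard bis-silylation of the primary and secondary hydroxyls.

Step 6
Reactants: 8 (2S,3S)-2-{[(4-methoxybenzyl)oxy]methyl}-3-[(triethylsilyloxy)methyl]-2-[(1S)-1-(triethylsilyloxy)prop-2-en-1-yl]oxirane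
Product: 10 (2R,3S)-3-{[(4-methoxybenzyl)oxy]methyl}-3-[(1S)-1-(triethylsilyloxy)prop-2-en-1-yl]oxirane-2-carbaldehyde, via alkoxysulfonium chloride 9 (not isolated)
Conditions: (COCl)2, DMSO, CH2Cl2, -78 to -35 °C; then Et3N, -78 to 0 °C
Reagents that add atoms: none
Why: Swern oxidation in which chlorodimethylsulfonium chloride cleaves and oxidises the unhindered primary triethylsilyl ether directly while the secondary one survives.

Step 7
Reactants: 10 (2R,3S)-3-{[(4-methoxybenzyl)oxy]methyl}-3-[(1S)-1-(triethylsilyloxy)prop-2-en-1-yl]oxirane-2-carbaldehyde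
Product: 12 1-{(2S,3S)-3-{[(4-methoxybenzyl)oxy]methyl}-3-[(1S)-1-(triethylsilyloxy)prop-2-en-1-yl]oxiran-2-yl}prop-2-en-1-yl acetate (C1 epimer mixture), via bromomagnesium alkoxide 11 (not isolated)
Conditions: CH2=CHMgBr, THF, -78 °C; then Ac2O, -78 °C to rt
Reagents that add atoms: vinylmagnesium bromide, C=C[Mg]Br; acetic anhydride, CC(=O)OC(C)=O
Why: Grignard 1,2-addition followed by O-acylation of the alkoxide, with the C1 configuration irrelevant because C1 ends as the ketone.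

Step 8
Reactants: 12 1-{(2S,3S)-3-{[(4-methoxybenzyl)oxy]methyl}-3-[(1S)-1-(triethylsilyloxy)prop-2-en-1-yl]oxiran-2-yl}prop-2-en-1-yl acetate
Product: 13 (4S,5S,6S)-5,6-epoxy-5-{[(4-methoxybenzyl)oxy]methyl}-4-(triethylsilyloxy)cyclohex-2-en-1-yl acetate (C1 epimer mixture)
Conditions: second-generation Grubbs catalyst RuCl2(=CHPh)(PCy3)(1,3-dimesitylimidazolidin-2-ylidene) (5 mol%), CH2Cl2 (5 mM), 40 °C
Reagents that add atoms: none
Why: Ring-closing metathesis of two monosubstituted alkenes held cis on the oxirane closes the cyclohexene (C2=C3) with loss of ethene and touches no stereocentre.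

Step 9
Reactants: 13 (4S,5S,6S)-5,6-epoxy-5-{[(4-methoxybenzyl)oxy]methyl}-4-(triethylsilyloxy)cyclohex-2-en-1-yl acetate
Product: 14 (4S,5S,6S)-5,6-epoxy-5-(hydroxymethyl)-4-(triethylsilyloxy)cyclohex-2-en-1-yl acetate (C1 epimer mixture)
Conditions: DDQ (1.3 equiv), CH2Cl2/pH 7 buffer, 0 °C
Reagents that add atoms: none
Why: Oxidative cleavage of the 4-methoxybenzyl ether by benzylic hydride abstraction, under which silyl ether, acetate, epoxide and the isolated alkene are inert.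

Step 10
Reactants: 14 (4S,5S,6S)-5,6-epoxy-5-(hydroxymethyl)-4-(triethylsilyloxy)cyclohex-2-en-1-yl acetate
Product: 15 (4S,5S,6S)-5,6-epoxy-5-formyl-4-(triethylsilyloxy)cyclohex-2-en-1-yl acetate (fragment A, C1 epimer mixture)
Conditions: Dess–Martin periodinane, NaHCO3, CH2Cl2, 0 °C to rt
Reagents that add atoms: none
Why: Dess–Martin oxidation of the primary alcohol to an aldehyde whose α-carbon is quaternary and cannot epimerise.

**Fragment B (steps 11–20)**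

Step 11
Reactants: 16 pent-4-yn-1-ol
Product: 18 (E)-5-iodo-4-methylpent-4-en-1-ol, via alkenyldimethylalane 17 (not isolated)
Conditions: AlMe3 (3 equiv), Cp2ZrCl2 (0.25 equiv), CH2Cl2, 0 °C to rt; then I2, THF, -30 °C
Reagents that add atoms: trimethylaluminium, C[Al](C)C; iodine, II
Why: Negishi carboalumination adds Me and Al syn across the terminal alkyne (Al terminal) and iodinolysis with retention gives the E iodide (C6'=C7').

Step 12
Reactants: 18 (E)-5-iodo-4-methylpent-4-en-1-ol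
Product: 19 (E)-5-iodo-4-methylpent-4-enal
Conditions: Dess–Martin periodinane, NaHCO3, CH2Cl2, rt
Reagents that add atoms: none
Why: Dess–Martin oxidation of a primary alcohol without touching the alkenyl iodide.

Step 13
Reactants: 19 (E)-5-iodo-4-methylpent-4-enal
Product: 20 ethyl (2Z,6E)-7-iodo-2,6-dimethylhepta-2,6-dienoate
Conditions: ethyl 2-[bis(2,2,2-trifluoroethoxy)phosphoryl]propanoate, KN(SiMe3)2, 18-crown-6, THF, -78 °C
Reagents that add atoms: ethyl 2-[bis(2,2,2-trifluoroethoxy)phosphoryl]propanoate, CCOC(=O)C(C)P(=O)(OCC(F)(F)F)OCC(F)(F)F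
Why: Still–Gennari olefination, whose fast irreversible elimination from the kinetic adduct gives the Z trisubstituted enoate (C10'=C11').

Step 14
Reactants: 20 ethyl (2Z,6E)-7-iodo-2,6-dimethylhepta-2,6-dienoate
Product: 21 (2Z,6E)-7-iodo-2,6-dimethylhepta-2,6-dien-1-ol
Conditions: iBu2AlH (2.5 equiv), CH2Cl2, -78 °C
Reagents that add atoms: none
Why: 1,2-Reduction of the enoate to the allylic alcohol with both alkene geometries and the alkenyl iodide intact.

Step 15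
Reactants: 21 (2Z,6E)-7-iodo-2,6-dimethylhepta-2,6-dien-1-ol
Product: 22 tert-butyl{[(2Z,6E)-7-iodo-2,6-dimethylhepta-2,6-dien-1-yl]oxy}dimethylsilane
Conditions: tBuMe2SiCl, imidazole, CH2Cl2, rt
Reagents that add atoms: tert-butylchlorodimethylsilane, CC(C)(C)[Si](C)(C)Cl
Why: Silylation gives a primary silyl ether that survives all later steps and falls in the final fluoride step.

Step 16
Reactants: 23 1,4-bis(trimethylsilyl)buta-1,3-diyne
Product: 25 (trimethylsilyl)buta-1,3-diyne, via lithium butadiynide 24 (not isolated)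
Conditions: MeLi·LiBr (1 equiv), Et2O, rt; then H2O
Reagents that add atoms: none
Why: Selective mono-desilylation by attack of MeLi at one silicon, the resulting acetylide being inert to a second cleavage until protonated.

Step 17
Reactants: 25 (trimethylsilyl)buta-1,3-diyne
Product: 26 trimethyl[(E)-4-(4,4,5,5-tetramethyl-1,3,2-dioxaborolan-2-yl)but-3-en-1-yn-1-yl]silane
Conditions: pinacolborane, Cp2Zr(H)Cl (5 mol%), Et3N (10 mol%), CH2Cl2, rt
Reagents that add atoms: pinacolborane, CC1(C)OBOC1(C)C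
Why: Cp2Zr(H)Cl-catalysed hydroboration adds H–B syn and anti-Markovnikov to the terminal alkyne only, giving the E alkenylboronate (C4'=C5').

Step 18
Reactants: 22 tert-butyl{[(2Z,6E)-7-iodo-2,6-dimethylhepta-2,6-dien-1-yl]oxy}dimethylsilane, 26 trimethyl[(E)-4-(4,4,5,5-tetramethyl-1,3,2-dioxaborolan-2-yl)but-3-en-1-yn-1-yl]silane
Product: 27 tert-butyl{[(2Z,6E,8E)-2,6-dimethyl-11-(trimethylsilyl)undeca-2,6,8-trien-10-yn-1-yl]oxy}dimethylsilane
Conditions: Pd(PPh3)4 (5 mol%), K3PO4 (aq.), THF, 45 °C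
Reagents that add atoms: none
Why: Suzuki–Miyaura alkenyl–alkenyl coupling forms C5'–C6' with retention of both alkene geometries.

Step 19
Reactants: 27 tert-butyl{[(2Z,6E,8E)-2,6-dimethyl-11-(trimethylsilyl)undeca-2,6,8-trien-10-yn-1-yl]oxy}dimethylsilane
Product: 28 tert-butyl{[(2Z,6E,8E)-2,6-dimethylundeca-2,6,8-trien-10-yn-1-yl]oxy}dimethylsilane
Conditions: K2CO3 (cat.), MeOH, rt
Reagents that add atoms: none
Why: Methanolytic protodesilylation of the alkynylsilane, to which the silyl ether is stable.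

Step 20
Reactants: 28 tert-butyl{[(2Z,6E,8E)-2,6-dimethylundeca-2,6,8-trien-10-yn-1-yl]oxy}dimethylsilane
Product: 30 tert-butyl{[(2Z,6E,8E,10E)-11-iodo-2,6,10-trimethylundeca-2,6,8,10-tetraen-1-yl]oxy}dimethylsilane (fragment B), via trienyldimethylalane 29 (not isolated)
Conditions: AlMe3 (3 equiv), Cp2ZrCl2 (0.5 equiv), CH2Cl2, 0 °C to rt; then I2, THF, -30 °C
Reagents that add atoms: trimethylaluminium, C[Al](C)C; iodine, II
Why: Negishi carboalumination of the conjugated terminal alkyne (syn, Al terminal) and iodinolysis with retention give the E trisubstituted iodide (C2'=C3').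

**Coupling and endgame (steps 21–29)**

Step 21
Reactants: 15 (4S,5S,6S)-5,6-epoxy-5-formyl-4-(triethylsilyloxy)cyclohex-2-en-1-yl acetate, 30 tert-butyl{[(2Z,6E,8E,10E)-11-iodo-2,6,10-trimethylundeca-2,6,8,10-tetraen-1-yl]oxy}dimethylsilane
Product: 31 (4S,5S,6S)-5-[(2'E,4'E,6'E,10'Z)-12'-(tert-butyldimethylsilyloxy)-1'-hydroxy-3',7',11'-trimethyldodeca-2',4',6',10'-tetraen-1'-yl]-5,6-epoxy-4-(triethylsilyloxy)cyclohex-2-en-1-yl acetate (C1/C1' epimer mixture)
Conditions: CrCl2 (6 equiv), NiCl2 (1 mol%), DMSO, rt, dark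
Reagents that add atoms: none
Why: Nozaki–Hiyama–Kishi coupling adds the alkenyl–CrCl2 species (geometry retained) to the aldehyde only, tolerating acetate, epoxide and silyl ethers, and the C1' mixture is corrected in the next two steps.

Step 22
Reactants: 31 the C1' carbinol mixture
Product: 32 (4S,5S,6S)-5-[(2'E,4'E,6'E,10'Z)-12'-(tert-butyldimethylsilyloxy)-3',7',11'-trimethyl-1'-oxododeca-2',4',6',10'-tetraen-1'-yl]-5,6-epoxy-4-(triethylsilyloxy)cyclohex-2-en-1-yl acetate (C1 epimer mixture)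
Conditions: Dess–Martin periodinane, NaHCO3, CH2Cl2, 0 °C
Reagents that add atoms: none
Why: Dess–Martin oxidation converges both C1' epimers to one trienyl ketone.

Step 23
Reactants: 32 the C1' ketone
Product: 33 (1'S,4S,5S,6S)-5-[(2'E,4'E,6'E,10'Z)-12'-(tert-butyldimethylsilyloxy)-1'-hydroxy-3',7',11'-trimethyldodeca-2',4',6',10'-tetraen-1'-yl]-5,6-epoxy-4-(triethylsilyloxy)cyclohex-2-en-1-yl acetate (C1 epimer mixture)
Conditions: Zn(BH4)2, Et2O, -30 °C
Reagents that add atoms: none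
Why: Chelation-controlled 1,2-reduction of an α,β-epoxy ketone, in which Zn(BH4)2 bridges the carbonyl and epoxide oxygens and hydride enters anti to the epoxide C6 carbon, giving the anti (erythro) epoxy alcohol, which is 1'S.

Step 24
Reactants: 33 the (1'S)-alcohol
Product: 34 (1'S,4S,5S,6S)-5-[(2'E,4'E,6'E,10'Z)-12'-(tert-butyldimethylsilyloxy)-3',7',11'-trimethyl-1'-(triethylsilyloxy)dodeca-2',4',6',10'-tetraen-1'-yl]-5,6-epoxy-4-(triethylsilyloxy)cyclohex-2-en-1-yl acetate (C1 epimer mixture)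
Conditions: Et3SiOTf, 2,6-lutidine, CH2Cl2, -78 °C
Reagents that add atoms: triethylsilyl trifluoromethanesulfonate, CC[Si](CC)(CC)OS(=O)(=O)C(F)(F)F
Why: Silyl triflate silylation is strong enough for the hindered C1' hydroxyl and masks it before C1 is oxidised.

Step 25
Reactants: 34 the bis(triethylsilyl) acetate
Product: 35 (1'S,4S,5S,6S)-5-[(2'E,4'E,6'E,10'Z)-12'-(tert-butyldimethylsilyloxy)-3',7',11'-trimethyl-1'-(triethylsilyloxy)dodeca-2',4',6',10'-tetraen-1'-yl]-5,6-epoxy-4-(triethylsilyloxy)cyclohex-2-en-1-ol (C1 epimer mixture)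
Conditions: K2CO3, MeOH, 0 °C
Reagents that add atoms: none
Why: Mild transesterification removes the only ester while secondary triethylsilyl and primary TBS ethers survive.

Step 26
Reactants: 35 the C1 alcohol
Product: 36 (1'S,4S,5S,6R)-5-[(2'E,4'E,6'E,10'Z)-12'-(tert-butyldimethylsilyloxy)-3',7',11'-trimethyl-1'-(triethylsilyloxy)dodeca-2',4',6',10'-tetraen-1'-yl]-5,6-epoxy-4-(triethylsilyloxy)cyclohex-2-en-1-one
Conditions: Dess–Martin periodinane, NaHCO3, CH2Cl2, 0 °C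
Reagents that add atoms: none
Why: Dess–Martin oxidation of the allylic alcohol converges both C1 epimers to the epoxy-enone.

Step 27
Reactants: 36 the epoxy-enone
Product: 37 (1'S,4S,5R,6R)-5-[(2'E,4'E,6'E,10'Z)-12'-(tert-butyldimethylsilyloxy)-3',7',11'-trimethyl-1'-(triethylsilyloxy)dodeca-2',4',6',10'-tetraen-1'-yl]-5,6-epoxy-2-(hydroxymethyl)-4-(triethylsilyloxy)cyclohex-2-en-1-one
Conditions: aq. HCHO (37%), DMAP (0.5 equiv), THF/H2O, rt
Reagents that add atoms: formaldehyde, C=O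
Why: Morita–Baylis–Hillman reaction, in which DMAP adds to C3, the enolate captures formaldehyde at C2 and elimination restores the enone without touching a stereocentre.

Step 28
Reactants: 37 the hydroxymethyl enone
Product: 38 (1'S,4S,5R,6R)-2-(acetoxymethyl)-5-[(2'E,4'E,6'E,10'Z)-12'-(tert-butyldimethylsilyloxy)-3',7',11'-trimethyl-1'-(triethylsilyloxy)dodeca-2',4',6',10'-tetraen-1'-yl]-5,6-epoxy-4-(triethylsilyloxy)cyclohex-2-en-1-one
Conditions: Ac2O, pyridine, CH2Cl2, 0 °C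
Reagents that add atoms: acetic anhydride, CC(=O)OC(C)=O
Why: O-Acetylation of the only free hydroxyl, run without DMAP to avoid allylic displacement of the new acetate.

Step 29
Reactants: 38 the fully protected acetate
Product: 39 (4S,5R,6R)-2-(acetoxymethyl)-5-[(1S,2E,4E,6E,10Z)-1,12-dihydroxy-3,7,11-trimethyldodeca-2,4,6,10-tetraen-1-yl]-5,6-epoxy-4-hydroxycyclohex-2-en-1-one
Conditions: HF·pyridine, pyridine, THF, 0 °C to rt
Reagents that add atoms: none
Why: Buffered fluoride desilylation removes both triethylsilyl ethers and the primary TBS ether without base, so the epoxy-enone and the allylic acetate survive.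

**Compound list**

1 | but-2-yne-1,4-diol | OCC#CCO | starting material
2 | 4-[(4-methoxybenzyl)oxy]but-2-yn-1-ol | OCC#CCOCc1ccc(OC)cc1 | intermediate
3 | sodium alkenylaluminate (cyclic, bis(2-methoxyethoxy)) | [Na+].COCCO[Al-]1(OCCOC)OCC=C1COCc1ccc(OC)cc1 | intermediate
4 | (Z)-3-iodo-4-[(4-methoxybenzyl)oxy]but-2-en-1-ol | OC/C=C(\I)COCc1ccc(OC)cc1 | intermediate
5 | acrolein | C=CC=O | starting material
6 | (2Z,4S)-3-{[(4-methoxybenzyl)oxy]methyl}hexa-2,5-diene-1,4-diol | C=C[C@H](O)/C(COCc1ccc(OC)cc1)=C\CO | intermediate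
7 | (1S)-1-[(2R,3S)-3-(hydroxymethyl)-2-{[(4-methoxybenzyl)oxy]methyl}oxiran-2-yl]prop-2-en-1-ol | C=C[C@H](O)[C@@]1(COCc2ccc(OC)cc2)O[C@H]1CO | intermediate
8 | (2S,3S)-2-{[(4-methoxybenzyl)oxy]methyl}-3-[(triethylsilyloxy)methyl]-2-[(1S)-1-(triethylsilyloxy)prop-2-en-1-yl]oxirane | C=C[C@H](O[Si](CC)(CC)CC)[C@@]1(COCc2ccc(OC)cc2)O[C@H]1CO[Si](CC)(CC)CC | intermediate
9 | alkoxydimethylsulfonium chloride of the C1 oxygen | C=C[C@H](O[Si](CC)(CC)CC)[C@@]1(COCc2ccc(OC)cc2)O[C@H]1CO[S+](C)C.[Cl-] | intermediate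
10 | (2R,3S)-3-{[(4-methoxybenzyl)oxy]methyl}-3-[(1S)-1-(triethylsilyloxy)prop-2-en-1-yl]oxirane-2-carbaldehyde | C=C[C@H](O[Si](CC)(CC)CC)[C@@]1(COCc2ccc(OC)cc2)O[C@H]1C=O | intermediate
11 | bromomagnesium alkoxide of the C1 carbinol (C1 epimers) | C=C[C@H](O[Si](CC)(CC)CC)[C@@]1(COCc2ccc(OC)cc2)O[C@H]1C(O[Mg]Br)C=C | intermediate
12 | 1-{(2S,3S)-3-{[(4-methoxybenzyl)oxy]methyl}-3-[(1S)-1-(triethylsilyloxy)prop-2-en-1-yl]oxiran-2-yl}prop-2-en-1-yl acetate (C1 epimers) | C=C[C@H](O[Si](CC)(CC)CC)[C@@]1(COCc2ccc(OC)cc2)O[C@H]1C(OC(C)=O)C=C | intermediate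
13 | (4S,5S,6S)-5,6-epoxy-5-{[(4-methoxybenzyl)oxy]methyl}-4-(triethylsilyloxy)cyclohex-2-en-1-yl acetate (C1 epimers) | CC(=O)OC1C=C[C@H](O[Si](CC)(CC)CC)[C@@]2(COCc3ccc(OC)cc3)O[C@H]21 | intermediate
14 | (4S,5S,6S)-5,6-epoxy-5-(hydroxymethyl)-4-(triethylsilyloxy)cyclohex-2-en-1-yl acetate (C1 epimers) | CC(=O)OC1C=C[C@H](O[Si](CC)(CC)CC)[C@@]2(CO)O[C@H]21 | intermediate
15 | (4S,5S,6S)-5,6-epoxy-5-formyl-4-(triethylsilyloxy)cyclohex-2-en-1-yl acetate (fragment A, C1 epimers) | CC(=O)OC1C=C[C@H](O[Si](CC)(CC)CC)[C@@]2(C=O)O[C@H]21 | intermediate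
16 | pent-4-yn-1-ol | C#CCCCO | starting material
17 | alkenyldimethylalane from 16 (O-aluminated) | C[Al](C)/C=C(\C)CCCO[Al](C)C | intermediate
18 | (E)-5-iodo-4-methylpent-4-en-1-ol | I/C=C(\C)CCCO | intermediate
19 | (E)-5-iodo-4-methylpent-4-enal | I/C=C(\C)CCC=O | intermediate
20 | ethyl (2Z,6E)-7-iodo-2,6-dimethylhepta-2,6-dienoate | I/C=C(\C)CC/C=C(/C)C(=O)OCC | intermediate
21 | (2Z,6E)-7-iodo-2,6-dimethylhepta-2,6-dien-1-ol | I/C=C(\C)CC/C=C(/C)CO | intermediate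
22 | tert-butyl{[(2Z,6E)-7-iodo-2,6-dimethylhepta-2,6-dien-1-yl]oxy}dimethylsilane | I/C=C(\C)CC/C=C(/C)CO[Si](C)(C)C(C)(C)C | intermediate
23 | 1,4-bis(trimethylsilyl)buta-1,3-diyne | C[Si](C)(C)C#CC#C[Si](C)(C)C | starting material
24 | lithium (trimethylsilyl)butadiynide | [Li]C#CC#C[Si](C)(C)C | intermediate
25 | (trimethylsilyl)buta-1,3-diyne | C#CC#C[Si](C)(C)C | intermediate
26 | trimethyl[(E)-4-(4,4,5,5-tetramethyl-1,3,2-dioxaborolan-2-yl)but-3-en-1-yn-1-yl]silane | C[Si](C)(C)C#C/C=C/B1OC(C)(C)C(C)(C)O1 | intermediate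
27 | tert-butyl{[(2Z,6E,8E)-2,6-dimethyl-11-(trimethylsilyl)undeca-2,6,8-trien-10-yn-1-yl]oxy}dimethylsilane | C[Si](C)(C)C#C/C=C/C=C(\C)CC/C=C(/C)CO[Si](C)(C)C(C)(C)C | intermediate
28 | tert-butyl{[(2Z,6E,8E)-2,6-dimethylundeca-2,6,8-trien-10-yn-1-yl]oxy}dimethylsilane | C#C/C=C/C=C(\C)CC/C=C(/C)CO[Si](C)(C)C(C)(C)C | intermediate
29 | trienyldimethylalane from 28 | C[Al](C)/C=C(C)/C=C/C=C(\C)CC/C=C(/C)CO[Si](C)(C)C(C)(C)C | intermediate
30 | tert-butyl{[(2Z,6E,8E,10E)-11-iodo-2,6,10-trimethylundeca-2,6,8,10-tetraen-1-yl]oxy}dimethylsilane (fragment B) | I/C=C(C)/C=C/C=C(\C)CC/C=C(/C)CO[Si](C)(C)C(C)(C)C | intermediate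
31 | (4S,5S,6S)-5-[(2'E,4'E,6'E,10'Z)-12'-(tert-butyldimethylsilyloxy)-1'-hydroxy-3',7',11'-trimethyldodeca-2',4',6',10'-tetraen-1'-yl]-5,6-epoxy-4-(triethylsilyloxy)cyclohex-2-en-1-yl acetate (C1/C1' epimers) | CC(=O)OC1C=C[C@H](O[Si](CC)(CC)CC)[C@@]2(C(O)/C=C(C)/C=C/C=C(\C)CC/C=C(/C)CO[Si](C)(C)C(C)(C)C)O[C@H]21 | intermediate
32 | (4S,5S,6S)-5-[(2'E,4'E,6'E,10'Z)-12'-(tert-butyldimethylsilyloxy)-3',7',11'-trimethyl-1'-oxododeca-2',4',6',10'-tetraen-1'-yl]-5,6-epoxy-4-(triethylsilyloxy)cyclohex-2-en-1-yl acetate (C1 epimers) | CC(=O)OC1C=C[C@H](O[Si](CC)(CC)CC)[C@@]2(C(=O)/C=C(C)/C=C/C=C(\C)CC/C=C(/C)CO[Si](C)(C)C(C)(C)C)O[C@H]21 | intermediate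
33 | (1'S,4S,5S,6S)-5-[(2'E,4'E,6'E,10'Z)-12'-(tert-butyldimethylsilyloxy)-1'-hydroxy-3',7',11'-trimethyldodeca-2',4',6',10'-tetraen-1'-yl]-5,6-epoxy-4-(triethylsilyloxy)cyclohex-2-en-1-yl acetate (C1 epimers) | CC(=O)OC1C=C[C@H](O[Si](CC)(CC)CC)[C@@]2([C@@H](O)/C=C(C)/C=C/C=C(\C)CC/C=C(/C)CO[Si](C)(C)C(C)(C)C)O[C@H]21 | intermediate
34 | (1'S,4S,5S,6S)-5-[(2'E,4'E,6'E,10'Z)-12'-(tert-butyldimethylsilyloxy)-3',7',11'-trimethyl-1'-(triethylsilyloxy)dodeca-2',4',6',10'-tetraen-1'-yl]-5,6-epoxy-4-(triethylsilyloxy)cyclohex-2-en-1-yl acetate (C1 epimers) | CC(=O)OC1C=C[C@H](O[Si](CC)(CC)CC)[C@@]2([C@@H](O[Si](CC)(CC)CC)/C=C(C)/C=C/C=C(\C)CC/C=C(/C)CO[Si](C)(C)C(C)(C)C)O[C@H]21 | intermediate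
35 | (1'S,4S,5S,6S)-5-[(2'E,4'E,6'E,10'Z)-12'-(tert-butyldimethylsilyloxy)-3',7',11'-trimethyl-1'-(triethylsilyloxy)dodeca-2',4',6',10'-tetraen-1'-yl]-5,6-epoxy-4-(triethylsilyloxy)cyclohex-2-en-1-ol (C1 epimers) | OC1C=C[C@H](O[Si](CC)(CC)CC)[C@@]2([C@@H](O[Si](CC)(CC)CC)/C=C(C)/C=C/C=C(\C)CC/C=C(/C)CO[Si](C)(C)C(C)(C)C)O[C@H]21 | intermediate
36 | (1'S,4S,5S,6R)-5-[(2'E,4'E,6'E,10'Z)-12'-(tert-butyldimethylsilyloxy)-3',7',11'-trimethyl-1'-(triethylsilyloxy)dodeca-2',4',6',10'-tetraen-1'-yl]-5,6-epoxy-4-(triethylsilyloxy)cyclohex-2-en-1-one | O=C1C=C[C@H](O[Si](CC)(CC)CC)[C@@]2([C@@H](O[Si](CC)(CC)CC)/C=C(C)/C=C/C=C(\C)CC/C=C(/C)CO[Si](C)(C)C(C)(C)C)O[C@H]21 | intermediate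
37 | (1'S,4S,5R,6R)-5-[(2'E,4'E,6'E,10'Z)-12'-(tert-butyldimethylsilyloxy)-3',7',11'-trimethyl-1'-(triethylsilyloxy)dodeca-2',4',6',10'-tetraen-1'-yl]-5,6-epoxy-2-(hydroxymethyl)-4-(triethylsilyloxy)cyclohex-2-en-1-one | O=C1C(CO)=C[C@H](O[Si](CC)(CC)CC)[C@@]2([C@@H](O[Si](CC)(CC)CC)/C=C(C)/C=C/C=C(\C)CC/C=C(/C)CO[Si](C)(C)C(C)(C)C)O[C@H]21 | intermediate
38 | (1'S,4S,5R,6R)-2-(acetoxymethyl)-5-[(2'E,4'E,6'E,10'Z)-12'-(tert-butyldimethylsilyloxy)-3',7',11'-trimethyl-1'-(triethylsilyloxy)dodeca-2',4',6',10'-tetraen-1'-yl]-5,6-epoxy-4-(triethylsilyloxy)cyclohex-2-en-1-one | CC(=O)OCC1=C[C@H](O[Si](CC)(CC)CC)[C@@]2([C@@H](O[Si](CC)(CC)CC)/C=C(C)/C=C/C=C(\C)CC/C=C(/C)CO[Si](C)(C)C(C)(C)C)O[C@H]2C1=O | intermediate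
39 | (4S,5R,6R)-2-(acetoxymethyl)-5-[(1S,2E,4E,6E,10Z)-1,12-dihydroxy-3,7,11-trimethyldodeca-2,4,6,10-tetraen-1-yl]-5,6-epoxy-4-hydroxycyclohex-2-en-1-one | CC(=O)OCC1=C[C@H](O)[C@@]2([C@@H](O)/C=C(C)/C=C/C=C(\C)CC/C=C(/C)CO)O[C@H]2C1=O | target

**Totals**
Total step count: 29. Longest linear sequence: 19 steps (steps 1–10, then 21–29).

**Three steps most likely to fail, each with a fallback**

Step 3 (asymmetric addition to acrolein). The ee may be low with a volatile enal and a substrate carrying a free hydroxyl. The fallback sets out from 4 and comes back at 6. Silylation of 4 (tBuMe2SiCl, imidazole) gives tert-butyl{[(Z)-3-iodo-4-(4-methoxybenzyloxy)but-2-en-1-yl]oxy}dimethylsilane F1. Iodine–lithium exchange (tBuLi, Et2O, -78 °C) and addition to acrolein 5 give racemic (4Z)-6-(tert-butyldimethylsilyloxy)-4-[(4-methoxybenzyloxy)methyl]hexa-1,4-dien-3-ol F2. MnO2 oxidation gives the cross-conjugated (4Z)-6-(tert-butyldimethylsilyloxy)-4-[(4-methoxybenzyloxy)methyl]hexa-1,4-dien-3-one F3. Reduction with (R)-2-methyl-CBS-oxazaborolidine and BH3·SMe2, with vinyl as the small group, gives (3S,4Z)-6-(tert-butyldimethylsilyloxy)-4-[(4-methoxybenzyloxy)methyl]hexa-1,4-dien-3-ol F4. Bu4NF then returns diol 6.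

Step 23 (facial selectivity of the epoxy-ketone reduction). The bulky C4 substituent sits on the face that the chelate model asks hydride to use, so the wrong C1' epimer may dominate. The fallback sets out from 32 and comes back at 34, and replaces epoxide chelation by 1,3-induction from C4. HF·pyridine in pyridine/THF at 0 °C removes the secondary triethylsilyl ether before the primary TBS ether and gives (4S,5R,6S)-5-[(2'E,4'E,6'E,10'Z)-12'-(tert-butyldimethylsilyloxy)-3',7',11'-trimethyl-1'-oxododeca-2',4',6',10'-tetraen-1'-yl]-5,6-epoxy-4-hydroxycyclohex-2-en-1-yl acetate F5. Evans–Saksena reduction (Me4NBH(OAc)3, MeCN/AcOH, -30 °C) delivers hydride from the C4 alkoxyborohydride and gives the 1,3-anti diol (1'S,4S,5S,6S)-5-[(2'E,4'E,6'E,10'Z)-12'-(tert-butyldimethylsilyloxy)-1'-hydroxy-3',7',11'-trimethyldodeca-2',4',6',10'-tetraen-1'-yl]-5,6-epoxy-4-hydroxycyclohex-2-en-1-yl acetate F6; the C4 and C1' hydroxyls of the target are 1,3-anti. Double silylation (Et3SiOTf, 2,6-lutidine) returns 34.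

Step 27 (Morita–Baylis–Hillman on a hindered, base-sensitive epoxy-enone). The reaction may be slow or the amine may attack the epoxy-ketone. The fallback sets out from 36 and comes back at 37. α-Iodination (I2, pyridine, CH2Cl2, 0 °C, dark) gives (1'S,4S,5R,6R)-5-[(2'E,4'E,6'E,10'Z)-12'-(tert-butyldimethylsilyloxy)-3',7',11'-trimethyl-1'-(triethylsilyloxy)dodeca-2',4',6',10'-tetraen-1'-yl]-5,6-epoxy-2-iodo-4-(triethylsilyloxy)cyclohex-2-en-1-one F7. Stille coupling with Bu3SnCH2OH (Pd(PPh3)4, CuI, dioxane, 60 °C) installs the hydroxymethyl group and gives 37.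

**Further compounds**

F1 | step 3 | tert-butyl{[(Z)-3-iodo-4-(4-methoxybenzyloxy)but-2-en-1-yl]oxy}dimethylsilane | CC(C)(C)[Si](C)(C)OC/C=C(\I)COCc1ccc(OC)cc1
F2 | step 3 | racemic (4Z)-6-(tert-butyldimethylsilyloxy)-4-[(4-methoxybenzyloxy)methyl]hexa-1,4-dien-3-ol | C=CC(O)/C(COCc1ccc(OC)cc1)=C\CO[Si](C)(C)C(C)(C)C
F3 | step 3 | (4Z)-6-(tert-butyldimethylsilyloxy)-4-[(4-methoxybenzyloxy)methyl]hexa-1,4-dien-3-one | C=CC(=O)/C(COCc1ccc(OC)cc1)=C\CO[Si](C)(C)C(C)(C)C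
F4 | step 3 | (3S,4Z)-6-(tert-butyldimethylsilyloxy)-4-[(4-methoxybenzyloxy)methyl]hexa-1,4-dien-3-ol | C=C[C@H](O)/C(COCc1ccc(OC)cc1)=C\CO[Si](C)(C)C(C)(C)C
F5 | step 23 | (4S,5R,6S)-5-[(2'E,4'E,6'E,10'Z)-12'-(tert-butyldimethylsilyloxy)-3',7',11'-trimethyl-1'-oxododeca-2',4',6',10'-tetraen-1'-yl]-5,6-epoxy-4-hydroxycyclohex-2-en-1-yl acetate | CC(=O)OC1C=C[C@H](O)[C@@]2(C(=O)/C=C(C)/C=C/C=C(\C)CC/C=C(/C)CO[Si](C)(C)C(C)(C)C)O[C@H]21
F6 | step 23 | (1'S,4S,5S,6S)-5-[(2'E,4'E,6'E,10'Z)-12'-(tert-butyldimethylsilyloxy)-1'-hydroxy-3',7',11'-trimethyldodeca-2',4',6',10'-tetraen-1'-yl]-5,6-epoxy-4-hydroxycyclohex-2-en-1-yl acetate | CC(=O)OC1C=C[C@H](O)[C@@]2([C@@H](O)/C=C(C)/C=C/C=C(\C)CC/C=C(/C)CO[Si](C)(C)C(C)(C)C)O[C@H]21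
F7 | step 27 | (1'S,4S,5R,6R)-5-[(2'E,4'E,6'E,10'Z)-12'-(tert-butyldimethylsilyloxy)-3',7',11'-trimethyl-1'-(triethylsilyloxy)dodeca-2',4',6',10'-tetraen-1'-yl]-5,6-epoxy-2-iodo-4-(triethylsilyloxy)cyclohex-2-en-1-one | O=C1C(I)=C[C@H](O[Si](CC)(CC)CC)[C@@]2([C@@H](O[Si](CC)(CC)CC)/C=C(C)/C=C/C=C(\C)CC/C=C(/C)CO[Si](C)(C)C(C)(C)C)O[C@H]21
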